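**Strategy.** The route rests on disconnecting the benzylic CH2–aryl bond to the syringyl (4-hydroxy-3,5-dimethoxyphenyl) ring. That benzylic CH2, the neighbouring CH and the acetoxymethyl carbon on that CH are recognised as the exocyclic =CH2, C-α and C=O of an α-methylene-γ-butyrolactone, whose ring oxygen is the oxygen of the second acetoxymethyl group. A rhodium-catalysed 1,4-addition of the unprotected syringyl boronate to the (R)-β-veratrylmethyl-α-methylene lactone forges the bond, completes the lignan skeleton and creates the second stereocentre. Base equilibration then funnels that centre to the trans (3R,4R) lactone under control of the fixed β-centre. Reduction and lipase-catalysed acetylation of the two primary alcohols finish the synthesis.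

Key step: step 5

Assumption: both stereocentres of the target are R, which corresponds to the trans-(3R,4R) lactone 12. In step 2 the ligand enantiomer is the one that delivers the (R)-acid, expected to be the (4S,5S) ligand by analogy with other arylidenesuccinate half-esters; its antipode is used if the sense proves opposite.

Step 1
Reactants: 1 3,4-dimethoxybenzaldehyde (veratraldehyde); 2 dimethyl succinate
Product: 3 (E)-4-(3,4-dimethoxyphenyl)-3-(methoxycarbonyl)but-3-enoic acid
Conditions: NaOMe (2 equiv), MeOH, reflux; then aq. HCl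
Reagents that add atoms: none
Why: Stobbe condensation, in which the succinate enolate adds to the aldehyde, the aldolate lactonises onto the distal ester and E1cB opening of the paraconate should give the (E)-alkylidene half-ester with the free acid on the CH2 arm.

Step 2
Reactants: 3 (E)-4-(3,4-dimethoxyphenyl)-3-(methoxycarbonyl)but-3-enoic acid
Product: 4 (3R)-4-(3,4-dimethoxyphenyl)-3-(methoxycarbonyl)butanoic acid
Conditions: [Rh(cod)2]BF4 (1 mol %), (4S,5S)-MOD-DIOP (1.2 mol %), Et3N (1 equiv), H2 (1–5 atm), MeOH, 30 °C; then aq. HCl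
Reagents that add atoms: none
Why: Rh–bisphosphine asymmetric hydrogenation of an itaconate-type half-ester, in which the carboxylate and the C=C chelate rhodium so that H2 is delivered to one enantioface and the (R) centre is set under catalyst control.

Step 3
Reactants: 4 (3R)-4-(3,4-dimethoxyphenyl)-3-(methoxycarbonyl)butanoic acid
Product: 6 (4R)-4-(3,4-dimethoxybenzyl)dihydrofuran-2(3H)-one, via (3R)-4-(3,4-dimethoxyphenyl)-3-(hydroxymethyl)butanoic acid 5 (not isolated)
Conditions: KOH (1.0 equiv), EtOH, 0 °C; CaCl2, NaBH4, EtOH, −10 °C to rt; then 2 M HCl, rt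
Reagents that add atoms: none
Why: chemoselective borohydride reduction, in which the potassium carboxylate is inert to Ca(BH4)2 while the methyl ester is reduced, and acidification lactonises the γ-hydroxy acid without touching the stereocentre.

Step 4
Reactants: 6 (4R)-4-(3,4-dimethoxybenzyl)dihydrofuran-2(3H)-one
Product: 9 (4R)-4-(3,4-dimethoxybenzyl)-3-methylidenedihydrofuran-2(3H)-one, via (3S,4R)-4-(3,4-dimethoxybenzyl)-3-[(dimethylamino)methyl]dihydrofuran-2(3H)-one 7 (not isolated), via [(3S,4R)-4-(3,4-dimethoxybenzyl)-2-oxotetrahydrofuran-3-yl]-N,N,N-trimethylmethanaminium iodide 8 (not isolated)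
Conditions: LDA (1.1 equiv), THF, −78 °C; CH2=NMe2+ I− (1.5 equiv), −78 °C to rt; MeI (excess), MeOH, rt; aq. NaHCO3, CH2Cl2, rt
Reagents that add atoms: Eschenmoser's salt (N,N-dimethylmethyleneiminium iodide), C=[N+](C)C.[I-] (supplies the =CH2 carbon); iodomethane, CI (its methyl is carried only by intermediate 8)
Why: Eschenmoser methylenation, that is Mannich aminomethylation of the lactone lithium enolate, exhaustive N-methylation and E1cB (Hofmann-type) elimination, with C-4 carrying no acidic hydrogen and therefore retained.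

Step 5
Reactants: 9 (4R)-4-(3,4-dimethoxybenzyl)-3-methylidenedihydrofuran-2(3H)-one; 10 2,6-dimethoxy-4-(4,4,5,5-tetramethyl-1,3,2-dioxaborolan-2-yl)phenol (2 equiv)
Product: 12 (3R,4R)-4-(3,4-dimethoxybenzyl)-3-(4-hydroxy-3,5-dimethoxybenzyl)dihydrofuran-2(3H)-one, via (4R)-4-(3,4-dimethoxybenzyl)-3-(4-hydroxy-3,5-dimethoxybenzyl)dihydrofuran-2(3H)-one as a mixture of C-3 epimers 11 (not isolated)
Conditions: [Rh(cod)OH]2 (2.5 mol %), 1,4-dioxane/H2O (10:1), 50 °C; then solvent switch, DBU (3 equiv), toluene/THF, 80 °C; aq. NH4Cl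
Reagents that add atoms: none
Why: The Rh(I)–OH complex transmetalates boronate 10 to an aryl–Rh(I) species that inserts the s-cis-locked exocyclic C=CH2 of 9 with the aryl carbon going to the terminal CH2 (the only regiochemistry that gives the stabilised Rh oxa-π-allyl enolate), and water protonates this enolate at C-3 and regenerates Rh–OH, so the benzylic CH2–aryl bond and the complete dibenzylbutyrolactone skeleton arise in one catalytic operation. The closest known reaction type is the Hayashi–Miyaura rhodium-catalysed 1,4-addition of arylboron reagents to α-substituted acrylates and α-methylene carbonyl compounds with protonation of the enolate. No ring is closed; the lactone of 9 is a temporary ring that locks the acceptor and is opened in step 6. The new stereocentre C-3 is first set by protonation of the enolate, expected mainly anti to the C-4 benzyl group (cis lactone), so the epimeric mixture 11 is then funnelled by DBU-mediated enolisation–reprotonation to the thermodynamically preferred trans lactone, the controlling element being the fixed, non-enolisable (R)-C-4 centre from step 2, which makes trans equal to (3R,4R). The step needs 1,4-arylation to outrun Heck-type β-hydride elimination, exo-to-endo alkene migration and oxa-Michael addition of the phenol, which the aqueous medium (fast protonolysis of the Rh enolate), the absence of strong base in the arylation stage and the two methoxy groups flanking the phenol should secure; protodeboronation of the electron-rich boronate is offset by the excess of 10.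

Step 6
Reactants: 12 (3R,4R)-4-(3,4-dimethoxybenzyl)-3-(4-hydroxy-3,5-dimethoxybenzyl)dihydrofuran-2(3H)-one
Product: 13 (2R,3R)-2-(3,4-dimethoxybenzyl)-3-(4-hydroxy-3,5-dimethoxybenzyl)butane-1,4-diol
Conditions: LiAlH4 (3 equiv), THF, 0 °C to rt; Rochelle salt work-up at pH about 6
Reagents that add atoms: none
Why: hydride reduction of the lactone to the 1,4-diol, in which the phenol only consumes one hydride as its aluminate and neither stereocentre is epimerised.

Step 7
Reactants: 13 (2R,3R)-2-(3,4-dimethoxybenzyl)-3-(4-hydroxy-3,5-dimethoxybenzyl)butane-1,4-diol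
Product: 14 Justin C, (2R,3R)-2-(3,4-dimethoxybenzyl)-3-(4-hydroxy-3,5-dimethoxybenzyl)butane-1,4-diyl diacetate
Conditions: immobilised Candida antarctica lipase B (a lipase, serine hydrolase), vinyl acetate (6 equiv), THF/MTBE, 40 °C
Reagents that add atoms: vinyl acetate, C=COC(C)=O
Why: lipase-catalysed irreversible transesterification, in which the acyl-enzyme should transfer acetyl to the two primary aliphatic alcohols but not to the hindered, poorly nucleophilic phenol, driven by tautomerisation of vinyl alcohol to acetaldehyde.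

**Compound list**

1 | 3,4-dimethoxybenzaldehyde (veratraldehyde) | COc1ccc(C=O)cc1OC | starting material
2 | dimethyl succinate | COC(=O)CCC(=O)OC | starting material
3 | (E)-4-(3,4-dimethoxyphenyl)-3-(methoxycarbonyl)but-3-enoic acid | COC(=O)/C(CC(=O)O)=C/c1ccc(OC)c(OC)c1 | intermediate
4 | (3R)-4-(3,4-dimethoxyphenyl)-3-(methoxycarbonyl)butanoic acid | COC(=O)[C@@H](CC(=O)O)Cc1ccc(OC)c(OC)c1 | intermediate
5 | (3R)-4-(3,4-dimethoxyphenyl)-3-(hydroxymethyl)butanoic acid (present as its carboxylate, not isolated) | OC(=O)C[C@H](CO)Cc1ccc(OC)c(OC)c1 | intermediate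
6 | (4R)-4-(3,4-dimethoxybenzyl)dihydrofuran-2(3H)-one | O=C1C[C@@H](Cc2ccc(OC)c(OC)c2)CO1 | intermediate
7 | (3S,4R)-4-(3,4-dimethoxybenzyl)-3-[(dimethylamino)methyl]dihydrofuran-2(3H)-one (not isolated) | O=C1OC[C@H](Cc2ccc(OC)c(OC)c2)[C@H]1CN(C)C | intermediate
8 | [(3S,4R)-4-(3,4-dimethoxybenzyl)-2-oxotetrahydrofuran-3-yl]-N,N,N-trimethylmethanaminium iodide (not isolated) | O=C1OC[C@H](Cc2ccc(OC)c(OC)c2)[C@H]1C[N+](C)(C)C.[I-] | intermediate
9 | (4R)-4-(3,4-dimethoxybenzyl)-3-methylidenedihydrofuran-2(3H)-one | C=C1C(=O)OC[C@@H]1Cc1ccc(OC)c(OC)c1 | intermediate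
10 | 2,6-dimethoxy-4-(4,4,5,5-tetramethyl-1,3,2-dioxaborolan-2-yl)phenol | COc1cc(B2OC(C)(C)C(C)(C)O2)cc(OC)c1O | starting material
11 | (4R)-4-(3,4-dimethoxybenzyl)-3-(4-hydroxy-3,5-dimethoxybenzyl)dihydrofuran-2(3H)-one, mixture of C-3 epimers (not isolated) | O=C1OC[C@H](Cc2ccc(OC)c(OC)c2)C1Cc1cc(OC)c(O)c(OC)c1 | intermediate
12 | (3R,4R)-4-(3,4-dimethoxybenzyl)-3-(4-hydroxy-3,5-dimethoxybenzyl)dihydrofuran-2(3H)-one | O=C1OC[C@H](Cc2ccc(OC)c(OC)c2)[C@H]1Cc1cc(OC)c(O)c(OC)c1 | intermediate
13 | (2R,3R)-2-(3,4-dimethoxybenzyl)-3-(4-hydroxy-3,5-dimethoxybenzyl)butane-1,4-diol | COc1ccc(C[C@@H](CO)[C@H](CO)Cc2cc(OC)c(O)c(OC)c2)cc1OC | intermediate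
14 | Justin C, (2R,3R)-2-(3,4-dimethoxybenzyl)-3-(4-hydroxy-3,5-dimethoxybenzyl)butane-1,4-diyl diacetate | COc1ccc(C[C@@H](COC(C)=O)[C@H](COC(C)=O)Cc2cc(OC)c(O)c(OC)c2)cc1OC | target

**Total step count:** 7. **Longest linear sequence:** 7 steps (1 to 14); boronate 10 enters as a commercial fragment in step 5.

**Steps most likely to fail**

Step 5. Protodeboronation of the electron-rich phenolic boronate may outpace insertion, and the cis-to-trans equilibration may stop short of full convergence. The fallback sets out from 9 and comes back at 12, forming the same bond with a protected, stoichiometric aryl nucleophile. Commercial 4-bromo-2,6-dimethoxyphenol is benzylated (BnBr, K2CO3, DMF) to 2-(benzyloxy)-5-bromo-1,3-dimethoxybenzene F1. Magnesium in THF converts it to [4-(benzyloxy)-3,5-dimethoxyphenyl]magnesium bromide F2. Copper-catalysed conjugate addition of F2 to 9 (CuBr·SMe2 20 mol %, THF, −40 °C, NH4Cl quench) should give (4R)-3-[4-(benzyloxy)-3,5-dimethoxybenzyl]-4-(3,4-dimethoxybenzyl)dihydrofuran-2(3H)-one as C-3 epimers F3. DBU in toluene at 80 °C should equilibrate F3 to the trans (3R,4R) benzyl ether F4, and hydrogenolysis (H2, Pd/C, EtOAc) should release 12.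

Step 7. The second acylation of the hindered, β-branched diol may stall in the enzyme pocket, leaving monoacetates. The fallback sets out from 13 and comes back at 14. Peracetylation (Ac2O, pyridine, DMAP, CH2Cl2) should give (2R,3R)-2-(4-acetoxy-3,5-dimethoxybenzyl)-3-(3,4-dimethoxybenzyl)butane-1,4-diyl diacetate F5. Chemoselective aminolysis of its aryl acetate (pyrrolidine 1.1 equiv, MeCN, 0 °C) should then leave the two alkyl acetates and give 14.

Step 2. Enantiofacial discrimination in the hydrogenation may be insufficient, and no later step upgrades the enantiomeric purity. The fallback sets out from 3 and comes back at 4 by classical resolution. Hydrogenation over Pd/C (H2, MeOH) should give racemic 4-(3,4-dimethoxyphenyl)-3-(methoxycarbonyl)butanoic acid F6. Fractional crystallisation with one enantiomer of 1-phenylethylamine, chosen by screening, should give the less soluble 1-phenylethylammonium (3R)-4-(3,4-dimethoxyphenyl)-3-(methoxycarbonyl)butanoate F7. Acidification releases 4, and the unwanted enantiomer can be racemised with NaOMe and recycled.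

**Further compounds**

F1 | step 5 | 2-(benzyloxy)-5-bromo-1,3-dimethoxybenzene | COc1cc(Br)cc(OC)c1OCc1ccccc1
F2 | step 5 | [4-(benzyloxy)-3,5-dimethoxyphenyl]magnesium bromide | COc1cc([Mg]Br)cc(OC)c1OCc1ccccc1
F3 | step 5 | (4R)-3-[4-(benzyloxy)-3,5-dimethoxybenzyl]-4-(3,4-dimethoxybenzyl)dihydrofuran-2(3H)-one, mixture of C-3 epimers | O=C1OC[C@H](Cc2ccc(OC)c(OC)c2)C1Cc1cc(OC)c(OCc2ccccc2)c(OC)c1
F4 | step 5 | (3R,4R)-3-[4-(benzyloxy)-3,5-dimethoxybenzyl]-4-(3,4-dimethoxybenzyl)dihydrofuran-2(3H)-one | O=C1OC[C@H](Cc2ccc(OC)c(OC)c2)[C@H]1Cc1cc(OC)c(OCc2ccccc2)c(OC)c1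
F5 | step 7 | (2R,3R)-2-(4-acetoxy-3,5-dimethoxybenzyl)-3-(3,4-dimethoxybenzyl)butane-1,4-diyl diacetate | COc1ccc(C[C@@H](COC(C)=O)[C@H](COC(C)=O)Cc2cc(OC)c(OC(C)=O)c(OC)c2)cc1OC
F6 | step 2 | racemic 4-(3,4-dimethoxyphenyl)-3-(methoxycarbonyl)butanoic acid | COC(=O)C(CC(=O)O)Cc1ccc(OC)c(OC)c1
F7 | step 2 | 1-phenylethylammonium (3R)-4-(3,4-dimethoxyphenyl)-3-(methoxycarbonyl)butanoate (the structure does not show the hand of the amine) | COC(=O)[C@@H](CC(=O)[O-])Cc1ccc(OC)c(OC)c1.CC([NH3+])c1ccccc1
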